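**Retrosynthetic overview**
- The target is the desilylated form of its TBS ether; the amidine C–N bond to the imidazoledione is cut back to a 2-aminoimidazole and 1-methylparabanic acid, which is bought as the intact ring and attached last.
- The 2-NH2 group comes from C2-lithiation, azide transfer and Staudinger reduction of a 1-methyl-4,5-disubstituted imidazole.
- The N-methyl position is fixed by N3-methylation of an N1-(2-cyanoethyl)imidazole followed by loss of acrylonitrile.
- The imidazole is the only ring built: a van Leusen [3+2] cycloaddition of α-(4-methoxybenzyl)TosMIC with the aldimine from O-TBS-(R)-4-methoxymandelaldehyde and 3-aminopropanenitrile.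
- The carbinol stereocentre is bought in (R)-4-methoxymandelic acid and carried through unchanged; the carboxyl carbon becomes imidazole C4.

Assumption: (R)-4-methoxymandelic acid and 1-methylparabanic acid are catalogue compounds; the target carbinol centre is (R) (OH > imidazolyl > aryl > H), the same descriptor as in the acid.

**Route**

Step 1
Reactants: 1 p-toluenesulfonylmethyl isocyanide (TosMIC); 2 4-methoxybenzyl chloride
Product: 3 1-{[1-isocyano-2-(4-methoxyphenyl)ethyl]sulfonyl}-4-methylbenzene (racemic α-(4-methoxybenzyl)TosMIC)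
Conditions: 30% aq. NaOH, CH2Cl2, BnEt3NCl (cat.), 0 °C
Reagents that add atoms: none
Why: Phase-transfer SN2 C-alkylation of the doubly activated CH2 of TosMIC by the benzylic chloride stops at mono-alkylation; the new centre is racemic and disappears in step 4.

Step 2
Reactants: 4 (R)-4-methoxymandelic acid
Product: 5 tert-butyldimethylsilyl (2R)-2-[(tert-butyldimethylsilyl)oxy]-2-(4-methoxyphenyl)acetate
Conditions: TBSCl (2.4 equiv), imidazole (5 equiv), DMF, rt
Reagents that add atoms: tert-butyldimethylsilyl chloride, CC(C)(C)[Si](C)(C)Cl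
Why: Exhaustive Corey silylation masks the benzylic OH as a TBS ether and turns the acid into a reducible silyl ester under conditions that do not touch the C–H of the bought stereocentre.

Step 3
Reactants: 5 tert-butyldimethylsilyl (2R)-2-[(tert-butyldimethylsilyl)oxy]-2-(4-methoxyphenyl)acetate
Product: 6 (2R)-2-[(tert-butyldimethylsilyl)oxy]-2-(4-methoxyphenyl)acetaldehyde
Conditions: i-Bu2AlH (1.1 equiv), CH2Cl2, −78 °C; MeOH, then aq. potassium sodium tartrate; crude aldehyde used at once
Reagents that add atoms: none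
Why: Partial hydride reduction of the silyl ester stops at the aluminium hemiacetal at −78 °C and releases the aldehyde only on work-up, so the α-stereocentre is not enolised.

Step 4
Reactants: 6 (2R)-2-[(tert-butyldimethylsilyl)oxy]-2-(4-methoxyphenyl)acetaldehyde; 7 3-aminopropanenitrile; 3 α-(4-methoxybenzyl)TosMIC
Product: 10 3-{4-(4-methoxybenzyl)-5-[(R)-[(tert-butyldimethylsilyl)oxy](4-methoxyphenyl)methyl]-1H-imidazol-1-yl}propanenitrile, via aldimine 8 (not isolated), via 4-tosylimidazoline cycloadduct 9 (not isolated)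
Conditions: 7, 4 Å MS, CH2Cl2, 0 °C; then 3, K2CO3, DMF, 0 °C to rt
Reagents that add atoms: none
Why: Van Leusen base-induced [3+2] cycloaddition of the isocyanide C–N–C unit of 3 across the C=N of aldimine 8 gives imidazoline 9, which aromatises by loss of p-toluenesulfinic acid; the stereocentre is the one bought in 4 and is protected from epimerisation by the weak base, low temperature and immediate use of the imine.

Step 5
Reactants: 10 3-{4-(4-methoxybenzyl)-5-[(R)-[(tert-butyldimethylsilyl)oxy](4-methoxyphenyl)methyl]-1H-imidazol-1-yl}propanenitrile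
Product: 12 4-[(R)-[(tert-butyldimethylsilyl)oxy](4-methoxyphenyl)methyl]-5-(4-methoxybenzyl)-1-methyl-1H-imidazole, via imidazolium iodide 11 (not isolated)
Conditions: MeI (3 equiv), MeCN, 50 °C; evaporate excess MeI; then 1 M aq. NaOH, THF, rt
Reagents that add atoms: iodomethane, CI
Why: Menshutkin methylation at the only basic nitrogen (N3) followed by base-induced retro-aza-Michael loss of acrylonitrile from the imidazolium salt places the methyl group regiospecifically on the nitrogen next to the benzyl-bearing carbon.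

Step 6
Reactants: 12 4-[(R)-[(tert-butyldimethylsilyl)oxy](4-methoxyphenyl)methyl]-5-(4-methoxybenzyl)-1-methyl-1H-imidazole
Product: 15 4-[(R)-[(tert-butyldimethylsilyl)oxy](4-methoxyphenyl)methyl]-5-(4-methoxybenzyl)-1-methyl-1H-imidazol-2-amine, via 2-azidoimidazole 13 (not isolated), via iminophosphorane 14 (not isolated)
Conditions: n-BuLi, THF, −78 °C; 2,4,6-(i-Pr)3C6H2SO2N3, −78 to 0 °C; then PMe3, THF/H2O, rt to 50 °C
Reagents that add atoms: 2,4,6-triisopropylbenzenesulfonyl azide, CC(C)c1cc(C(C)C)c(S(=O)(=O)N=[N+]=[N-])c(C(C)C)c1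
Why: C2-lithiation of the N-methylimidazole at its most acidic C–H, electrophilic azide transfer and Staudinger reduction install the 2-NH2 group without acid or hydrogenolysis, so the benzylic silyl ether and its stereocentre are untouched.

Step 7
Reactants: 15 4-[(R)-[(tert-butyldimethylsilyl)oxy](4-methoxyphenyl)methyl]-5-(4-methoxybenzyl)-1-methyl-1H-imidazol-2-amine; 16 1-methylimidazolidine-2,4,5-trione (1-methylparabanic acid)
Product: 18 4-({4-[(R)-[(tert-butyldimethylsilyl)oxy](4-methoxyphenyl)methyl]-5-(4-methoxybenzyl)-1-methyl-1H-imidazol-2-yl}amino)-1-methyl-1H-imidazole-2,5-dione, via O-silyl imidate 17 (not isolated)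
Conditions: 16, N,O-bis(trimethylsilyl)acetamide, MeCN, 80 °C; then 15, toluene, 110 °C; MeOH quench
Reagents that add atoms: none
Why: Silylation of the N3–H/C4=O lactam of 16 gives imidate 17, which undergoes addition–elimination (amidine-forming condensation) with the exocyclic amine only at C4, the carbonyl remote from N-methyl.

Step 8
Reactants: 18 4-({4-[(R)-[(tert-butyldimethylsilyl)oxy](4-methoxyphenyl)methyl]-5-(4-methoxybenzyl)-1-methyl-1H-imidazol-2-yl}amino)-1-methyl-1H-imidazole-2,5-dione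
Product: 19 4-({4-[(R)-hydroxy(4-methoxyphenyl)methyl]-5-(4-methoxybenzyl)-1-methyl-1H-imidazol-2-yl}amino)-1-methyl-1H-imidazole-2,5-dione (CNP0288484.1)
Conditions: Bu4NF, AcOH (1:1), THF, 0 °C to rt; chromatography on Et3N-deactivated silica
Reagents that add atoms: none
Why: Buffered fluoride desilylation frees the carbinol without acid, so the doubly activated benzylic C–O bond cannot ionise and the (R) configuration is kept.

**Compound list**
1 | p-toluenesulfonylmethyl isocyanide (TosMIC) | [C-]#[N+]CS(=O)(=O)c1ccc(C)cc1 | starting material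
2 | 4-methoxybenzyl chloride | COc1ccc(CCl)cc1 | starting material
3 | 1-{[1-isocyano-2-(4-methoxyphenyl)ethyl]sulfonyl}-4-methylbenzene (racemic) | [C-]#[N+]C(Cc1ccc(OC)cc1)S(=O)(=O)c1ccc(C)cc1 | intermediate
4 | (R)-4-methoxymandelic acid, (2R)-2-hydroxy-2-(4-methoxyphenyl)acetic acid | OC(=O)[C@H](O)c1ccc(OC)cc1 | starting material
5 | tert-butyldimethylsilyl (2R)-2-[(tert-butyldimethylsilyl)oxy]-2-(4-methoxyphenyl)acetate | CC(C)(C)[Si](C)(C)OC(=O)[C@H](O[Si](C)(C)C(C)(C)C)c1ccc(OC)cc1 | intermediate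
6 | (2R)-2-[(tert-butyldimethylsilyl)oxy]-2-(4-methoxyphenyl)acetaldehyde | O=C[C@H](O[Si](C)(C)C(C)(C)C)c1ccc(OC)cc1 | intermediate
7 | 3-aminopropanenitrile | NCCC#N | starting material
8 | 3-{[(1E,2R)-2-[(tert-butyldimethylsilyl)oxy]-2-(4-methoxyphenyl)ethylidene]amino}propanenitrile | N#CCC/N=C/[C@H](O[Si](C)(C)C(C)(C)C)c1ccc(OC)cc1 | intermediate (not isolated)
9 | 3-{4-(4-methoxybenzyl)-5-[(R)-[(tert-butyldimethylsilyl)oxy](4-methoxyphenyl)methyl]-4-tosyl-4,5-dihydro-1H-imidazol-1-yl}propanenitrile (ring C4/C5 diastereomer mixture) | N#CCCN1C=NC(Cc2ccc(OC)cc2)(S(=O)(=O)c2ccc(C)cc2)C1[C@H](O[Si](C)(C)C(C)(C)C)c1ccc(OC)cc1 | intermediate (not isolated)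
10 | 3-{4-(4-methoxybenzyl)-5-[(R)-[(tert-butyldimethylsilyl)oxy](4-methoxyphenyl)methyl]-1H-imidazol-1-yl}propanenitrile | N#CCCn1cnc(Cc2ccc(OC)cc2)c1[C@H](O[Si](C)(C)C(C)(C)C)c1ccc(OC)cc1 | intermediate
11 | 1-(2-cyanoethyl)-4-(4-methoxybenzyl)-5-[(R)-[(tert-butyldimethylsilyl)oxy](4-methoxyphenyl)methyl]-3-methylimidazolium iodide | N#CCC[n+]1cn(C)c(Cc2ccc(OC)cc2)c1[C@H](O[Si](C)(C)C(C)(C)C)c1ccc(OC)cc1.[I-] | intermediate (not isolated)
12 | 4-[(R)-[(tert-butyldimethylsilyl)oxy](4-methoxyphenyl)methyl]-5-(4-methoxybenzyl)-1-methyl-1H-imidazole | COc1ccc(Cc2c([C@H](O[Si](C)(C)C(C)(C)C)c3ccc(OC)cc3)ncn2C)cc1 | intermediate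
13 | 2-azido-4-[(R)-[(tert-butyldimethylsilyl)oxy](4-methoxyphenyl)methyl]-5-(4-methoxybenzyl)-1-methyl-1H-imidazole | COc1ccc(Cc2c([C@H](O[Si](C)(C)C(C)(C)C)c3ccc(OC)cc3)nc(N=[N+]=[N-])n2C)cc1 | intermediate (not isolated)
14 | N-(trimethylphosphoranylidene) derivative of amine 15 | COc1ccc(Cc2c([C@H](O[Si](C)(C)C(C)(C)C)c3ccc(OC)cc3)nc(N=P(C)(C)C)n2C)cc1 | intermediate (not isolated)
15 | 4-[(R)-[(tert-butyldimethylsilyl)oxy](4-methoxyphenyl)methyl]-5-(4-methoxybenzyl)-1-methyl-1H-imidazol-2-amine | COc1ccc(Cc2c([C@H](O[Si](C)(C)C(C)(C)C)c3ccc(OC)cc3)nc(N)n2C)cc1 | intermediate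
16 | 1-methylimidazolidine-2,4,5-trione (1-methylparabanic acid) | CN1C(=O)NC(=O)C1=O | starting material
17 | 1-methyl-4-[(trimethylsilyl)oxy]-1H-imidazole-2,5-dione | CN1C(=O)N=C(O[Si](C)(C)C)C1=O | intermediate (not isolated)
18 | 4-({4-[(R)-[(tert-butyldimethylsilyl)oxy](4-methoxyphenyl)methyl]-5-(4-methoxybenzyl)-1-methyl-1H-imidazol-2-yl}amino)-1-methyl-1H-imidazole-2,5-dione | COc1ccc(Cc2c([C@H](O[Si](C)(C)C(C)(C)C)c3ccc(OC)cc3)nc(NC3=NC(=O)N(C)C3=O)n2C)cc1 | intermediate
19 | 4-({4-[(R)-hydroxy(4-methoxyphenyl)methyl]-5-(4-methoxybenzyl)-1-methyl-1H-imidazol-2-yl}amino)-1-methyl-1H-imidazole-2,5-dione | COc1ccc(Cc2c([C@H](O)c3ccc(OC)cc3)nc(NC3=NC(=O)N(C)C3=O)n2C)cc1 | target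

**Step count**
Total: 8 steps. Longest linear sequence: 7 steps (steps 2 to 8, from 4); step 1 is a one-step side branch.

**Three steps most likely to fail, with fallbacks**

Step 4 is the main risk. The α-aryl-α-silyloxy aldimine 8 can lose optical purity by imine–enamine tautomerism under base, and the tertiary carbanion of 3 adds slowly to a hindered imine; the ee should be checked by chiral HPLC at 10 or 12. The fallback sets out from 6 and comes back at 12, so step 5 falls away. Aldehyde 6 is condensed with p-toluenesulfonamide (Ti(OEt)4, CH2Cl2, rt) to N-[(1E,2R)-2-[(tert-butyldimethylsilyl)oxy]-2-(4-methoxyphenyl)ethylidene]-4-methylbenzenesulfonamide F2. Commercial N,O-dimethyl-L-tyrosine is formylated with acetic formic anhydride to N-formyl-N-methyl-O-methyl-L-tyrosine F3. F3 is cyclodehydrated with EDC·HCl in CH2Cl2 in the presence of F2 to the münchnone 4-(4-methoxybenzyl)-3-methyl-1,3-oxazol-3-ium-5-olate F4. Its 1,3-dipolar cycloaddition to the sulfonylimine (nucleophilic C4 to the imine carbon) is followed by loss of CO2 and sulfinic acid and gives 12 directly, with N-methyl already next to the benzyl-bearing carbon.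

Step 3 may over-reduce the silyl ester or give a mixture of aldehyde and alcohol. The fallback sets out from 5 and comes back at 6. Compound 5 is reduced completely with i-Bu2AlH (2.5 equiv, CH2Cl2, −78 to 0 °C) to (2R)-2-[(tert-butyldimethylsilyl)oxy]-2-(4-methoxyphenyl)ethan-1-ol F1, which is oxidised with Dess–Martin periodinane and NaHCO3 (CH2Cl2, 0 °C) to 6 under non-basic conditions.

Step 6 may suffer from competing benzylic lithiation, incomplete azide transfer or a sluggish Staudinger hydrolysis. The fallback sets out from 12 and comes back at 15 and avoids both the organolithium and the azide. Electrophilic bromination at the only free ring position (NBS, 1.0 equiv, MeCN, 0 °C) gives 2-bromo-4-[(R)-[(tert-butyldimethylsilyl)oxy](4-methoxyphenyl)methyl]-5-(4-methoxybenzyl)-1-methyl-1H-imidazole F5. C–N cross-coupling with LiN(SiMe3)2 as ammonia surrogate (Pd2(dba)3 as zerovalent palladium source, tBuBrettPhos, THF, 65 °C) and mild aqueous work-up gives 15.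

Further compounds
F1 | step 3 | (2R)-2-[(tert-butyldimethylsilyl)oxy]-2-(4-methoxyphenyl)ethan-1-ol | OC[C@H](O[Si](C)(C)C(C)(C)C)c1ccc(OC)cc1
F2 | step 4 | N-[(1E,2R)-2-[(tert-butyldimethylsilyl)oxy]-2-(4-methoxyphenyl)ethylidene]-4-methylbenzenesulfonamide | Cc1ccc(cc1)S(=O)(=O)/N=C/[C@H](O[Si](C)(C)C(C)(C)C)c1ccc(OC)cc1
F3 | step 4 | N-formyl-N-methyl-O-methyl-L-tyrosine | O=CN(C)[C@@H](Cc1ccc(OC)cc1)C(=O)O
F4 | step 4 | 4-(4-methoxybenzyl)-3-methyl-1,3-oxazol-3-ium-5-olate | C[n+]1coc([O-])c1Cc1ccc(OC)cc1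
F5 | step 6 | 2-bromo-4-[(R)-[(tert-butyldimethylsilyl)oxy](4-methoxyphenyl)methyl]-5-(4-methoxybenzyl)-1-methyl-1H-imidazole | COc1ccc(Cc2c([C@H](O[Si](C)(C)C(C)(C)C)c3ccc(OC)cc3)nc(Br)n2C)cc1
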